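**Plan**

- Retrosynthesis cuts, in this order: the bond between C1' of ring A and the carbonyl carbon (aryllithium plus aldehyde), both C1''–C2'' bonds of the prenyl groups on ring B, and the two bonds from C3 and C5 of ring B to the benzylic C1'' carbons (formaldehyde).
- Enabling feature: each prenyl group hangs from a benzylic CH2 on C3 or C5 of ring B, ortho to the C4 hydroxyl, so each C1''–C2'' bond is the 1,4-addition of an isobutenyl nucleophile to an ortho-quinone methide of that phenol.
- Forward: 3-(4-hydroxyphenyl)propan-1-ol is bis-hydroxymethylated and peracetylated, and isobutenylmagnesium bromide then builds both prenyl groups in one operation.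
- The chain is then joined to ring A: phenol MOM protection, oxidation to the aldehyde, addition of lithiated tris-MOM phloroglucinol, oxidation to the ketone, acidic MOM removal. No ring is formed anywhere.
- Stereochemistry: the target has no stereocentre and no stereogenic double bond. The carbinol centre of step 7 is racemic and is erased by the oxidation in step 8.

Key step: step 3

Assumption on the chemistry: in step 3 the chain acetate, an ordinary primary alkyl ester, is taken to be cleaved last, on warming. Intermediates 7–11 are drawn accordingly; the order does not change the product.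

**Route**

Step 1
Reactants: 1 3-(4-hydroxyphenyl)propan-1-ol; 2 formaldehyde
Product: 4 4-(3-hydroxypropyl)-2,6-bis(hydroxymethyl)phenol, via mono(hydroxymethyl) phenol 3 (not isolated)
Conditions: 37% aq CH2O (5 equiv), NaOH (1.2 equiv), H2O, 25 °C, 3 d; then AcOH to pH 6
Reagents that add atoms: formaldehyde (second equivalent of 2), C=O
Why: Lederer–Manasse hydroxymethylation, in which the sodium phenoxide can attack formaldehyde only through its two free ortho carbons because the para position carries the propanol chain, so two equivalents of formaldehyde are taken up one after the other, and room temperature should keep the hydroxymethyl phenols from condensing to diarylmethanes.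

Step 2
Reactants: 4 4-(3-hydroxypropyl)-2,6-bis(hydroxymethyl)phenol
Product: 5 4-(3-acetoxypropyl)-2,6-bis(acetoxymethyl)phenyl acetate
Conditions: Ac2O (6 equiv), pyridine, DMAP (cat.), CH2Cl2, 0 °C to rt
Reagents that add atoms: acetic anhydride, CC(=O)OC(C)=O
Why: DMAP-catalysed acylation should convert the phenol, both benzylic alcohols and the chain alcohol into acetates, as is routine for salicyl alcohols.

Step 3
Reactants: 5 4-(3-acetoxypropyl)-2,6-bis(acetoxymethyl)phenyl acetate; 6 2-methylprop-1-enylmagnesium bromide
Product: 12 4-(3-hydroxypropyl)-2,6-bis(3-methylbut-2-enyl)phenol, via bromomagnesium phenoxide 7 (not isolated), via first ortho-quinone methide 8 (not isolated), via monoprenyl bromomagnesium phenoxide 9 (not isolated), via second ortho-quinone methide 10 (not isolated), via diprenyl phenoxide chain acetate 11 (not isolated)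
Conditions: 6 (8 equiv, 0.5 M in THF), THF, −78 °C, slow addition of 5; warm to 0 °C, then rt; sat. aq NH4Cl
Reagents that add atoms: 2-methylprop-1-enylmagnesium bromide (second equivalent of 6), CC(C)=C[Mg]Br
Why: Proposed new method: 6 first cleaves the aryl acetate, the most electrophilic of the four esters, to bromomagnesium phenoxide 7, which expels one ortho benzylic acetate to give ortho-quinone methide 8; 1,4-addition of the isobutenyl group to its exocyclic methylene rearomatises the ring to phenoxide 9, which repeats expulsion (10) and addition on the other side to give 11, whose chain acetate is cleaved on warming. The closest known reaction type is the organomagnesium-triggered release of a single ortho-quinone methide from an O-acylated salicyl alcohol derivative with in situ conjugate addition of an alkenyl Grignard reagent, while two successive quinone methides from one 2,6-bis(acyloxymethyl)phenol are known with heteroatom nucleophiles. No ring is closed and no stereocentre is formed, and the new double bonds carry two identical methyl groups, so no alkene geometry arises. The step needs aryl ester cleavage and acetate expulsion to run ahead of direct attack on the benzylic esters, and conjugate addition to run ahead of quinone methide oligomerisation. The first should be secured by the better phenoxide leaving group of the aryl ester and by the intramolecular, magnesium-assisted expulsion at the benzylic carbon, the second by slow addition of 5 to a large excess of 6 at −78 °C so that each quinone methide forms in the presence of its trap. Regiochemistry is not in question, because the blocked para position and the two CH2OAc groups fix both sites ortho to the C4 oxygen of ring B.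

Step 4
Reactants: 12 4-(3-hydroxypropyl)-2,6-bis(3-methylbut-2-enyl)phenol
Product: 13 3-[4-(methoxymethoxy)-3,5-bis(3-methylbut-2-enyl)phenyl]propan-1-ol
Conditions: MOMCl (1.2 equiv), Cs2CO3 (1.5 equiv), MeCN, 0 °C to rt
Reagents that add atoms: chloromethyl methyl ether (MOMCl), COCCl
Why: Chemoselective Williamson-type O-alkylation, since Cs2CO3 deprotonates the phenol but not the primary alcohol and the small, very reactive chloromethyl ether should alkylate the phenoxide despite its two ortho substituents.

Step 5
Reactants: 13 3-[4-(methoxymethoxy)-3,5-bis(3-methylbut-2-enyl)phenyl]propan-1-ol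
Product: 14 3-[4-(methoxymethoxy)-3,5-bis(3-methylbut-2-enyl)phenyl]propanal
Conditions: Dess–Martin periodinane (1.3 equiv), NaHCO3, CH2Cl2, 0 °C to rt
Reagents that add atoms: none
Why: Buffered Dess–Martin oxidation takes a primary alcohol to the aldehyde without over-oxidation and should leave the trisubstituted alkenes and the aryl MOM ether untouched.

Step 6
Reactants: 15 phloroglucinol
Product: 16 1,3,5-tris(methoxymethoxy)benzene
Conditions: MOMCl (4 equiv), i-Pr2NEt (5 equiv), CH2Cl2, 0 °C to rt
Reagents that add atoms: chloromethyl methyl ether (MOMCl), COCCl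
Why: Standard threefold MOM ether formation, in which the hard chloromethyl ether with a hindered amine base favours O-alkylation over C-alkylation of phloroglucinol.

Step 7
Reactants: 14 3-[4-(methoxymethoxy)-3,5-bis(3-methylbut-2-enyl)phenyl]propanal; 16 1,3,5-tris(methoxymethoxy)benzene
Product: 18 3-[4-(methoxymethoxy)-3,5-bis(3-methylbut-2-enyl)phenyl]-1-[2,4,6-tris(methoxymethoxy)phenyl]propan-1-ol (racemic), via 2,4,6-tris(methoxymethoxy)phenyllithium 17 (not isolated)
Conditions: 16 (1.4 equiv), n-BuLi (1.3 equiv), THF, 0 °C, 1 h; then 14, −78 °C; sat. aq NH4Cl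
Reagents that add atoms: none
Why: Directed ortho-metalation followed by 1,2-addition: the three ring CH positions of 16 are equivalent and each lies between two MOM ethers, so a single aryllithium forms and should add to the aldehyde at −78 °C faster than it enolises it; the carbinol centre arises without control as a racemate and is removed in step 8.

Step 8
Reactants: 18 3-[4-(methoxymethoxy)-3,5-bis(3-methylbut-2-enyl)phenyl]-1-[2,4,6-tris(methoxymethoxy)phenyl]propan-1-ol
Product: 19 3-[4-(methoxymethoxy)-3,5-bis(3-methylbut-2-enyl)phenyl]-1-[2,4,6-tris(methoxymethoxy)phenyl]propan-1-one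
Conditions: Dess–Martin periodinane (1.5 equiv), NaHCO3, CH2Cl2, rt
Reagents that add atoms: none
Why: Dess–Martin oxidation of the hindered secondary benzylic alcohol to the aryl ketone tolerates MOM ethers and prenyl groups and removes the only stereocentre of the route.

Step 9
Reactants: 19 3-[4-(methoxymethoxy)-3,5-bis(3-methylbut-2-enyl)phenyl]-1-[2,4,6-tris(methoxymethoxy)phenyl]propan-1-one
Product: 20 4,2',4',6'-tetrahydroxy-3,5-diprenyldihydrochalcone
Conditions: 3 M aq HCl, MeOH, 25 to 40 °C
Reagents that add atoms: none
Why: Acid-catalysed acetal exchange with methanol cleaves all four aryl MOM ethers, the two ortho to the carbonyl being activated by chelation, and the low temperature is chosen to stay below the onset of acid-catalysed cyclisation of the ortho-prenyl phenol.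

**Compound list**

1 | 3-(4-hydroxyphenyl)propan-1-ol | OCCCc1ccc(O)cc1 | starting material
2 | formaldehyde | C=O | starting material
3 | 2-(hydroxymethyl)-4-(3-hydroxypropyl)phenol | OCCCc1ccc(O)c(CO)c1 | intermediate
4 | 4-(3-hydroxypropyl)-2,6-bis(hydroxymethyl)phenol | OCCCc1cc(CO)c(O)c(CO)c1 | intermediate
5 | 4-(3-acetoxypropyl)-2,6-bis(acetoxymethyl)phenyl acetate | CC(=O)OCCCc1cc(COC(C)=O)c(OC(C)=O)c(COC(C)=O)c1 | intermediate
6 | 2-methylprop-1-enylmagnesium bromide | CC(C)=C[Mg]Br | starting material
7 | bromomagnesium 2,6-bis(acetoxymethyl)-4-(3-acetoxypropyl)phenoxide | CC(=O)OCCCc1cc(COC(C)=O)c(O[Mg]Br)c(COC(C)=O)c1 | intermediate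
8 | 2-(acetoxymethyl)-4-(3-acetoxypropyl)-6-methylidenecyclohexa-2,4-dien-1-one | C=C1C=C(CCCOC(C)=O)C=C(COC(C)=O)C1=O | intermediate
9 | bromomagnesium 2-(acetoxymethyl)-4-(3-acetoxypropyl)-6-(3-methylbut-2-enyl)phenoxide | CC(C)=CCc1cc(CCCOC(C)=O)cc(COC(C)=O)c1O[Mg]Br | intermediate
10 | 4-(3-acetoxypropyl)-6-methylidene-2-(3-methylbut-2-enyl)cyclohexa-2,4-dien-1-one | C=C1C=C(CCCOC(C)=O)C=C(CC=C(C)C)C1=O | intermediate
11 | bromomagnesium 4-(3-acetoxypropyl)-2,6-bis(3-methylbut-2-enyl)phenoxide | CC(C)=CCc1cc(CCCOC(C)=O)cc(CC=C(C)C)c1O[Mg]Br | intermediate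
12 | 4-(3-hydroxypropyl)-2,6-bis(3-methylbut-2-enyl)phenol | CC(C)=CCc1cc(CCCO)cc(CC=C(C)C)c1O | intermediate
13 | 3-[4-(methoxymethoxy)-3,5-bis(3-methylbut-2-enyl)phenyl]propan-1-ol | COCOc1c(CC=C(C)C)cc(CCCO)cc1CC=C(C)C | intermediate
14 | 3-[4-(methoxymethoxy)-3,5-bis(3-methylbut-2-enyl)phenyl]propanal | COCOc1c(CC=C(C)C)cc(CCC=O)cc1CC=C(C)C | intermediate
15 | phloroglucinol | Oc1cc(O)cc(O)c1 | starting material
16 | 1,3,5-tris(methoxymethoxy)benzene | COCOc1cc(OCOC)cc(OCOC)c1 | intermediate
17 | 2,4,6-tris(methoxymethoxy)phenyllithium | [Li]c1c(OCOC)cc(OCOC)cc1OCOC | intermediate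
18 | 3-[4-(methoxymethoxy)-3,5-bis(3-methylbut-2-enyl)phenyl]-1-[2,4,6-tris(methoxymethoxy)phenyl]propan-1-ol (racemic) | COCOc1cc(OCOC)c(C(O)CCc2cc(CC=C(C)C)c(OCOC)c(CC=C(C)C)c2)c(OCOC)c1 | intermediate
19 | 3-[4-(methoxymethoxy)-3,5-bis(3-methylbut-2-enyl)phenyl]-1-[2,4,6-tris(methoxymethoxy)phenyl]propan-1-one | COCOc1cc(OCOC)c(C(=O)CCc2cc(CC=C(C)C)c(OCOC)c(CC=C(C)C)c2)c(OCOC)c1 | intermediate
20 | 4,2',4',6'-tetrahydroxy-3,5-diprenyldihydrochalcone | CC(C)=CCc1cc(CCC(=O)c2c(O)cc(O)cc2O)cc(CC=C(C)C)c1O | target

**Step count and risks**

Total step count: 9. Longest linear sequence: 8 steps (steps 1–5 and 7–9); step 6 is a one-step side branch.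

**Step 3.** The Grignard reagent may add to the benzylic ester carbonyls before the phenoxide expels acetate, which leaves hydroxymethyl groups that cannot ionise. The quinone methide may also be intercepted by phenoxide and oligomerise.

The fallback uses known chemistry, sets out from 1 and returns at 13. Compound 1 is brominated at both ortho positions (NBS, 2 equiv, cat. i-Pr2NH, CH2Cl2, 0 °C) to give 2,6-dibromo-4-(3-hydroxypropyl)phenol F1. The acidic dibromophenol is converted selectively into its MOM ether (MOMCl, K2CO3, acetone) to give 3-[3,5-dibromo-4-(methoxymethoxy)phenyl]propan-1-ol F2. A twofold Stille coupling with tributyl(3-methylbut-2-enyl)stannane, catalysed by the zerovalent palladium complex Pd(PPh3)4 in DMF at 100 °C, should then give 13. The route continues at step 5.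

**Step 9.** Once the ring B phenol is liberated under acid, it may cyclise onto an ortho prenyl double bond to form a chroman. Methanol may also add to the alkenes, and the released formaldehyde equivalent may alkylate ring A.

The fallback sets out from 12 and returns at 20; it keeps the ring B oxygen masked by an acid-stable allyl group until the acid step is over. Compound 12 is allylated on the phenol (allyl bromide, K2CO3, acetone, reflux) to give 3-[4-(allyloxy)-3,5-bis(3-methylbut-2-enyl)phenyl]propan-1-ol F3. Dess–Martin oxidation gives 3-[4-(allyloxy)-3,5-bis(3-methylbut-2-enyl)phenyl]propanal F4. Addition of aryllithium 17, made from 16 as in step 7, at −78 °C gives racemic 3-[4-(allyloxy)-3,5-bis(3-methylbut-2-enyl)phenyl]-1-[2,4,6-tris(methoxymethoxy)phenyl]propan-1-ol F5. A second Dess–Martin oxidation gives 3-[4-(allyloxy)-3,5-bis(3-methylbut-2-enyl)phenyl]-1-[2,4,6-tris(methoxymethoxy)phenyl]propan-1-one F6. HCl in MeOH removes the three ring A MOM groups while the ring B oxygen stays allylated, so no chroman can form, and this gives 3-[4-(allyloxy)-3,5-bis(3-methylbut-2-enyl)phenyl]-1-(2,4,6-trihydroxyphenyl)propan-1-one F7. A Tsuji–Trost deallylation (Pd(PPh3)4 cat., morpholine, THF, rt) under neutral conditions then gives 20.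

**Step 7.** The hindered, basic aryllithium may take a proton from the α-CH2 of the enolisable aldehyde instead of adding to its carbonyl group. The enolate would then return aldehyde on work-up and feed aldol self-condensation.

The fallback replaces the aldehyde by an amide, which is far less acidic at the α-carbon and cannot undergo aldol reaction. It sets out from 13 and 16 and returns at 19, so step 8 is not needed. Alcohol 13 is oxidised directly to the acid with TEMPO (cat.) and PhI(OAc)2 in MeCN/H2O to give 3-[4-(methoxymethoxy)-3,5-bis(3-methylbut-2-enyl)phenyl]propanoic acid F8. Activation with 1,1'-carbonyldiimidazole in CH2Cl2, followed by N,O-dimethylhydroxylamine hydrochloride, gives the Weinreb amide N-methoxy-N-methyl-3-[4-(methoxymethoxy)-3,5-bis(3-methylbut-2-enyl)phenyl]propanamide F9. Aryllithium 17, made from 16 as in step 7, should add once to F9 at −78 to 0 °C, and the chelated tetrahedral intermediate collapses on aqueous NH4Cl work-up to ketone 19. The route continues at step 9.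

**Further compounds**

F1 | step 3 | 2,6-dibromo-4-(3-hydroxypropyl)phenol | OCCCc1cc(Br)c(O)c(Br)c1
F2 | step 3 | 3-[3,5-dibromo-4-(methoxymethoxy)phenyl]propan-1-ol | COCOc1c(Br)cc(CCCO)cc1Br
F3 | step 9 | 3-[4-(allyloxy)-3,5-bis(3-methylbut-2-enyl)phenyl]propan-1-ol | C=CCOc1c(CC=C(C)C)cc(CCCO)cc1CC=C(C)C
F4 | step 9 | 3-[4-(allyloxy)-3,5-bis(3-methylbut-2-enyl)phenyl]propanal | C=CCOc1c(CC=C(C)C)cc(CCC=O)cc1CC=C(C)C
F5 | step 9 | 3-[4-(allyloxy)-3,5-bis(3-methylbut-2-enyl)phenyl]-1-[2,4,6-tris(methoxymethoxy)phenyl]propan-1-ol (racemic) | C=CCOc1c(CC=C(C)C)cc(CCC(O)c2c(OCOC)cc(OCOC)cc2OCOC)cc1CC=C(C)C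
F6 | step 9 | 3-[4-(allyloxy)-3,5-bis(3-methylbut-2-enyl)phenyl]-1-[2,4,6-tris(methoxymethoxy)phenyl]propan-1-one | C=CCOc1c(CC=C(C)C)cc(CCC(=O)c2c(OCOC)cc(OCOC)cc2OCOC)cc1CC=C(C)C
F7 | step 9 | 3-[4-(allyloxy)-3,5-bis(3-methylbut-2-enyl)phenyl]-1-(2,4,6-trihydroxyphenyl)propan-1-one | C=CCOc1c(CC=C(C)C)cc(CCC(=O)c2c(O)cc(O)cc2O)cc1CC=C(C)C
F8 | step 7 | 3-[4-(methoxymethoxy)-3,5-bis(3-methylbut-2-enyl)phenyl]propanoic acid | COCOc1c(CC=C(C)C)cc(CCC(=O)O)cc1CC=C(C)C
F9 | step 7 | N-methoxy-N-methyl-3-[4-(methoxymethoxy)-3,5-bis(3-methylbut-2-enyl)phenyl]propanamide | COCOc1c(CC=C(C)C)cc(CCC(=O)N(C)OC)cc1CC=C(C)C
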